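Atoms are named by benzofuran numbering (O1, C2 aryl, C3 methyl, C3a allyl, C4, C5 OMe, C6 carbonyl, C7, C7a). The cyclohexadienone ring is cut at C6–C7 and C7a–C3a, leaving a two-carbon unit C7–C7a that is hung on O1 as a vinyl ether. The key step is an intramolecular formal [4+2] cycloaddition of an α-methoxy vinylketene (C3a=C4–C5(OMe)=C6=O) with this enol ether: it closes the carbocycle and the oxolane ring at once and sets quaternary C3a from C2/C3, which come from one catalytic anti-crotylation. It exploits the electrophilic C6, the O1-bearing C7a and the three-atom link C3a–C3–C2–O1. The precursor is an acyclic O-vinyl α-methoxy enoic acid; a final dehydrogenation gives C7=C7a.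

Key step: step 9

Step 1
Reactants: 1 3,4,5-trimethoxybenzaldehyde; 2 (E)-crotylboronic acid pinacol ester
Product: 3 (1S,2S)-2-methyl-1-(3,4,5-trimethoxyphenyl)but-3-en-1-ol
Conditions: (S)-TRIP [(S)-3,3'-bis(2,4,6-triisopropylphenyl)-1,1'-binaphthyl-2,2'-diyl hydrogen phosphate] (5 mol%), toluene, 4 Å sieves, −30 °C; aqueous work-up
Reagents that add atoms: none
Why: Chiral phosphoric acid-catalysed crotylboration through a closed chair transition state, in which the (E)-boronate gives the anti product and the (S)-catalyst should direct the crotyl group to the si face of the aldehyde, setting future C2 and C3.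

Step 2
Reactants: 3 (1S,2S)-2-methyl-1-(3,4,5-trimethoxyphenyl)but-3-en-1-ol
Product: 5 (1S,2S)-2-methyl-1-(3,4,5-trimethoxyphenyl)butane-1,4-diol, via alkylborane 4 (not isolated)
Conditions: 9-BBN (2.2 equiv), THF, 0 °C to rt; then NaOH, H2O2
Reagents that add atoms: hydrogen peroxide, OO
Why: Anti-Markovnikov hydroboration of the terminal alkene followed by oxidation of the C–B bond with retention (hydroboration–oxidation); no stereocentre is touched.

Step 3
Reactants: 5 (1S,2S)-2-methyl-1-(3,4,5-trimethoxyphenyl)butane-1,4-diol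
Product: 7 (4S,5S)-4-methyl-5-(3,4,5-trimethoxyphenyl)oxolan-2-one, via lactol 6 (not isolated)
Conditions: TEMPO (10 mol%), PhI(OAc)2 (2.5 equiv), CH2Cl2, rt
Reagents that add atoms: none
Why: Oxoammonium oxidation is selective for the primary alcohol, the hydroxy aldehyde closes to lactol 6 and this is oxidised again to the γ-lactone (oxidative lactonisation of a 1,4-diol).

Step 4
Reactants: 7 (4S,5S)-4-methyl-5-(3,4,5-trimethoxyphenyl)oxolan-2-one; 8 allyl bromide
Product: 9 (3S,4S,5S)-4-methyl-3-(prop-2-en-1-yl)-5-(3,4,5-trimethoxyphenyl)oxolan-2-one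
Conditions: LiN(iPr)2, THF, −78 °C; then 8, −78 to −40 °C
Reagents that add atoms: none
Why: Lactone enolate alkylation in which allyl bromide should enter anti to the neighbouring methyl group; this carbon (future C3a) is made planar again in step 9, so its configuration is not critical.

Step 5
Reactants: 9 (3S,4S,5S)-4-methyl-3-(prop-2-en-1-yl)-5-(3,4,5-trimethoxyphenyl)oxolan-2-one
Product: 10 (3S,4S,5S)-4-methyl-3-(prop-2-en-1-yl)-5-(3,4,5-trimethoxyphenyl)oxolan-2-ol (anomer mixture)
Conditions: iBu2AlH (1.1 equiv), CH2Cl2, −78 °C; aq. potassium sodium tartrate (KNaC4H4O6)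
Reagents that add atoms: none
Why: Partial reduction of a lactone to the lactol, which stops at the stable tetrahedral aluminate at low temperature.

Step 6
Reactants: 10 (3S,4S,5S)-4-methyl-3-(prop-2-en-1-yl)-5-(3,4,5-trimethoxyphenyl)oxolan-2-ol; 11 methyl 2-(dimethoxyphosphoryl)-2-methoxyacetate
Product: 12 methyl (2Z,4S,5S,6S)-6-hydroxy-2-methoxy-5-methyl-4-(prop-2-en-1-yl)-6-(3,4,5-trimethoxyphenyl)hex-2-enoate
Conditions: 11 (2.2 equiv), LiN(SiMe3)2 (2.2 equiv), THF, 0 °C to rt
Reagents that add atoms: none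
Why: Horner–Wadsworth–Emmons olefination on the open hydroxy aldehyde form of the lactol; the alkene geometry (2Z expected as the main isomer) is of no consequence because C4–C5 becomes a single bond in the ketene of step 9.

Step 7
Reactants: 12 methyl (2Z,4S,5S,6S)-6-hydroxy-2-methoxy-5-methyl-4-(prop-2-en-1-yl)-6-(3,4,5-trimethoxyphenyl)hex-2-enoate; 13 vinyl acetate
Product: 14 methyl (2Z,4S,5S,6S)-6-(ethenyloxy)-2-methoxy-5-methyl-4-(prop-2-en-1-yl)-6-(3,4,5-trimethoxyphenyl)hex-2-enoate
Conditions: [Ir(cod)Cl]2 (2 mol%), Na2CO3 (0.6 equiv), 13 (3 equiv), toluene, 100 °C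
Reagents that add atoms: none
Why: Iridium-catalysed transfer vinylation of the secondary alcohol (alkoxide addition to coordinated vinyl acetate, then β-acetate elimination); the C–O bond of the stereocentre is not broken.

Step 8
Reactants: 14 methyl (2Z,4S,5S,6S)-6-(ethenyloxy)-2-methoxy-5-methyl-4-(prop-2-en-1-yl)-6-(3,4,5-trimethoxyphenyl)hex-2-enoate
Product: 15 (2Z,4S,5S,6S)-6-(ethenyloxy)-2-methoxy-5-methyl-4-(prop-2-en-1-yl)-6-(3,4,5-trimethoxyphenyl)hex-2-enoic acid
Conditions: LiOH, THF/MeOH/H2O, rt; then dilute H3PO4 to pH 5, 0 °C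
Reagents that add atoms: lithium hydroxide, [Li+].[OH-]
Why: Saponification of the methyl ester; the vinyl ether is stable to base and the acid is set free at pH 5 in the cold to avoid enol ether hydrolysis.

Step 9
Reactants: 15 (2Z,4S,5S,6S)-6-(ethenyloxy)-2-methoxy-5-methyl-4-(prop-2-en-1-yl)-6-(3,4,5-trimethoxyphenyl)hex-2-enoic acid
Product: 18 (2S,3S,3aS,7aR)-5-methoxy-3-methyl-3a-(prop-2-en-1-yl)-2-(3,4,5-trimethoxyphenyl)-3,3a,7,7a-tetrahydro-1-benzofuran-6(2H)-one, via acid chloride 16 (not isolated), via vinylketene 17 (not isolated)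
Conditions: 1-chloro-N,N,2-trimethylprop-1-en-1-amine (1.2 equiv), CH2Cl2, 0 °C to rt; then slow addition to Et3N (5 equiv), toluene, 110 °C, high dilution
Reagents that add atoms: none
Why: Proposed new method: Et3N takes the γ-hydrogen (on future C3a) from acid chloride 16 in a 1,4-dehydrochlorination and gives α-methoxy vinylketene 17, in which the nucleophilic CH2 end of the tethered vinyl ether (C7) attacks the electrophilic ketene carbon (C6) while its oxygen-bearing carbon (C7a) bonds to the diene end C3a, an asynchronous, polarity-matched intramolecular [4+2] cycloaddition with the vinylketene as four-carbon partner. The closest known reaction types are the Et3N-mediated formation of vinylketenes from α,β-unsaturated acid chlorides with intramolecular capture by an alkene, the Diels–Alder reactions of silyl vinylketenes as dienes and the polar cycloaddition of ketenes with enol ethers; a vinylketene [4+2] with a tethered enol ether has not been shown. The cyclohexenone ring closes in the [4+2] mode (bonds C6–C7 and C7a–C3a) and the oxolane ring closes with it as the three-atom tether ring of a type 1 intramolecular Diels–Alder reaction (5-exo with respect to the enol ether). C3a is set by the C3 stereocentre through allylic strain: the smaller allyl group takes the inside position of the diene end and the tether the outside one, and in the five-ring transition state the C3 methyl turns to the C4–H side away from the allyl group, so that C7a should add to the face that leaves allyl trans to methyl and cis to the aryl group; C7a follows as the cis ring fusion and is erased in step 10. The step needs [4+2] over [2+2] periselectivity, reaction of the enol ether and not of the allyl alkene, and face selectivity: the three-atom tether allows only the five/six-ring mode without strain, the enol ether is far more nucleophilic than the allyl group, and a cyclobutenone from 4π closure of 17 or the other C3a=C4 isomer can return to 17 at 110 °C.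

Step 10
Reactants: 18 (2S,3S,3aS,7aR)-5-methoxy-3-methyl-3a-(prop-2-en-1-yl)-2-(3,4,5-trimethoxyphenyl)-3,3a,7,7a-tetrahydro-1-benzofuran-6(2H)-one
Product: 20 (2S,3S,3aS)-5-methoxy-3-methyl-3a-(prop-2-en-1-yl)-2-(3,4,5-trimethoxyphenyl)-3,3a-dihydro-1-benzofuran-6(2H)-one, via silyl dienol ether 19 (not isolated)
Conditions: Me3SiOTf, Et3N, CH2Cl2, 0 °C; then Pd(OAc)2 (1.1 equiv), MeCN, rt
Reagents that add atoms: none
Why: Saegusa–Ito oxidation, in which enolisation of the C6 ketone can only go towards C7 and the palladium enolate loses the C7a hydrogen by syn β-hydride elimination, giving the vinylogous ester and removing the C7a stereocentre.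

Compound list
1 | 3,4,5-trimethoxybenzaldehyde | O=Cc1cc(OC)c(OC)c(OC)c1 | starting material
2 | (E)-crotylboronic acid pinacol ester | C/C=C/CB1OC(C)(C)C(C)(C)O1 | starting material
3 | (1S,2S)-2-methyl-1-(3,4,5-trimethoxyphenyl)but-3-en-1-ol | O[C@H](c1cc(OC)c(OC)c(OC)c1)[C@H](C=C)C | intermediate
4 | (1S,2S)-4-(9-borabicyclo[3.3.1]nonan-9-yl)-2-methyl-1-(3,4,5-trimethoxyphenyl)butan-1-ol | O[C@H](c1cc(OC)c(OC)c(OC)c1)[C@H](CCB1C2CCCC1CCC2)C | intermediate
5 | (1S,2S)-2-methyl-1-(3,4,5-trimethoxyphenyl)butane-1,4-diol | O[C@H](c1cc(OC)c(OC)c(OC)c1)[C@H](CCO)C | intermediate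
6 | (4S,5S)-4-methyl-5-(3,4,5-trimethoxyphenyl)oxolan-2-ol (anomer mixture) | O1[C@H](c2cc(OC)c(OC)c(OC)c2)[C@H](CC1O)C | intermediate
7 | (4S,5S)-4-methyl-5-(3,4,5-trimethoxyphenyl)oxolan-2-one | O1[C@H](c2cc(OC)c(OC)c(OC)c2)[C@H](CC1=O)C | intermediate
8 | allyl bromide | C=CCBr | starting material
9 | (3S,4S,5S)-4-methyl-3-(prop-2-en-1-yl)-5-(3,4,5-trimethoxyphenyl)oxolan-2-one | O1[C@H](c2cc(OC)c(OC)c(OC)c2)[C@H]([C@H](CC=C)C1=O)C | intermediate
10 | (3S,4S,5S)-4-methyl-3-(prop-2-en-1-yl)-5-(3,4,5-trimethoxyphenyl)oxolan-2-ol (anomer mixture) | O1[C@H](c2cc(OC)c(OC)c(OC)c2)[C@H]([C@H](CC=C)C1O)C | intermediate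
11 | methyl 2-(dimethoxyphosphoryl)-2-methoxyacetate | COC(C(=O)OC)P(=O)(OC)OC | starting material
12 | methyl (2Z,4S,5S,6S)-6-hydroxy-2-methoxy-5-methyl-4-(prop-2-en-1-yl)-6-(3,4,5-trimethoxyphenyl)hex-2-enoate | O[C@H](c1cc(OC)c(OC)c(OC)c1)[C@H]([C@H](CC=C)/C=C(\OC)C(=O)OC)C | intermediate
13 | vinyl acetate | C=COC(C)=O | starting material
14 | methyl (2Z,4S,5S,6S)-6-(ethenyloxy)-2-methoxy-5-methyl-4-(prop-2-en-1-yl)-6-(3,4,5-trimethoxyphenyl)hex-2-enoate | C=CO[C@H](c1cc(OC)c(OC)c(OC)c1)[C@H]([C@H](CC=C)/C=C(\OC)C(=O)OC)C | intermediate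
15 | (2Z,4S,5S,6S)-6-(ethenyloxy)-2-methoxy-5-methyl-4-(prop-2-en-1-yl)-6-(3,4,5-trimethoxyphenyl)hex-2-enoic acid | C=CO[C@H](c1cc(OC)c(OC)c(OC)c1)[C@H]([C@H](CC=C)/C=C(\OC)C(=O)O)C | intermediate
16 | (2Z,4S,5S,6S)-6-(ethenyloxy)-2-methoxy-5-methyl-4-(prop-2-en-1-yl)-6-(3,4,5-trimethoxyphenyl)hex-2-enoyl chloride | C=CO[C@H](c1cc(OC)c(OC)c(OC)c1)[C@H]([C@H](CC=C)/C=C(\OC)C(=O)Cl)C | intermediate
17 | (3E,5S,6S)-6-(ethenyloxy)-2-methoxy-5-methyl-4-(prop-2-en-1-yl)-6-(3,4,5-trimethoxyphenyl)hexa-1,3-dien-1-one | C=CO[C@H](c1cc(OC)c(OC)c(OC)c1)[C@H](/C(CC=C)=C/C(OC)=C=O)C | intermediate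
18 | (2S,3S,3aS,7aR)-5-methoxy-3-methyl-3a-(prop-2-en-1-yl)-2-(3,4,5-trimethoxyphenyl)-3,3a,7,7a-tetrahydro-1-benzofuran-6(2H)-one | C=CC[C@]12C=C(OC)C(=O)C[C@H]1O[C@H](c1cc(OC)c(OC)c(OC)c1)[C@H]2C | intermediate
19 | {[(2S,3S,3aS,7aR)-5-methoxy-3-methyl-3a-(prop-2-en-1-yl)-2-(3,4,5-trimethoxyphenyl)-2,3,3a,7a-tetrahydro-1-benzofuran-6-yl]oxy}trimethylsilane | C=CC[C@]12C=C(OC)C(O[Si](C)(C)C)=C[C@H]1O[C@H](c1cc(OC)c(OC)c(OC)c1)[C@H]2C | intermediate
20 | (2S,3S,3aS)-5-methoxy-3-methyl-3a-(prop-2-en-1-yl)-2-(3,4,5-trimethoxyphenyl)-3,3a-dihydro-1-benzofuran-6(2H)-one | C=CC[C@]12C=C(OC)C(=O)C=C1O[C@H](c1cc(OC)c(OC)c(OC)c1)[C@H]2C | target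

Total step count: 10. Longest linear sequence: 10 steps (from 1).

Steps most likely to fail

Step 9 (Proposed new method). The vinylketene may be used up by dimerisation, by a 1,5-hydrogen shift from the inside allyl CH2 to the ketene carbon or by [2+2] pathways before the tethered [4+2] closure takes place, and the facial discrimination at C3a may be weak. The fallback uses known chemistry, makes the ring bonds one at a time, sets out from 9 and comes back at 18. Lactone 9 is deprotonated with LiN(iPr)2 and alkylated with the iodo ketal 2-(2-iodoethyl)-2-(methoxymethyl)-1,3-dioxolane F1 (made beforehand from 1-methoxybut-3-en-2-one with Me3SiI and then ethylene glycol). The electrophile should enter anti to the methyl group and give the dialkylated lactone F2, which already carries the target configuration at C3a. Reduction with iBu2AlH gives the lactol F3. Aqueous acid then KOH/MeOH removes the ketal and closes the ring by aldol condensation of the methoxymethyl ketone carbon (C5) onto the aldehyde (C4), giving the 2-methoxycyclohexenone F4 with the free side-chain alcohol. Me3SiOTf/Et3N (2 equiv) gives the bis-silyl compound F5, and Pd(OAc)2 in MeCN converts it into the cross-conjugated dienone silyl ether F6. K2CO3 in MeOH frees the dienone alcohol F7, which should add to C7a by oxa-Michael closure and give 18.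

Step 10. Enolisation next to the β-alkoxy group may open the oxolane by retro-oxa-Michael elimination, and the palladium may engage the allyl group. The fallback replaces the palladium-mediated dehydrogenation by a selenoxide elimination, sets out from 19 (made from 18 as in step 10) and comes back at 20. Silyl dienol ether 19 is treated with PhSeCl in CH2Cl2 at −78 °C, which should react at C7 faster than at the allyl group and give the 7-phenylselanyl ketone F8. H2O2 with pyridine at 0 °C gives the selenoxide F9, which loses PhSeOH by syn elimination across C7–C7a and gives 20.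

Step 7. Vinyl transfer to the hindered secondary benzylic alcohol may be slow, acetyl transfer may compete, and an iridium hydride may move the allyl double bond. The fallback builds the vinyl ether by acetal formation and elimination, sets out from 12 and comes back at 14. Alcohol 12 with ethyl vinyl ether and pyridinium p-toluenesulfonate gives the mixed acetal F10. Me3SiOTf/Et3N in CH2Cl2 at 0 °C then ionises the less hindered ethoxy group, and loss of a proton from the oxocarbenium ion gives vinyl ether 14.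

Further compounds
F1 | step 9 | 2-(2-iodoethyl)-2-(methoxymethyl)-1,3-dioxolane | ICCC1(COC)OCCO1
F2 | step 9 | (3R,4S,5S)-3-{2-[2-(methoxymethyl)-1,3-dioxolan-2-yl]ethyl}-4-methyl-3-(prop-2-en-1-yl)-5-(3,4,5-trimethoxyphenyl)oxolan-2-one | O1[C@H](c2cc(OC)c(OC)c(OC)c2)[C@H]([C@](CC=C)(CCC2(COC)OCCO2)C1=O)C
F3 | step 9 | (3R,4S,5S)-3-{2-[2-(methoxymethyl)-1,3-dioxolan-2-yl]ethyl}-4-methyl-3-(prop-2-en-1-yl)-5-(3,4,5-trimethoxyphenyl)oxolan-2-ol (anomer mixture) | O1[C@H](c2cc(OC)c(OC)c(OC)c2)[C@H]([C@](CC=C)(CCC2(COC)OCCO2)C1O)C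
F4 | step 9 | (4R)-4-[(1S,2S)-1-hydroxy-1-(3,4,5-trimethoxyphenyl)propan-2-yl]-2-methoxy-4-(prop-2-en-1-yl)cyclohex-2-en-1-one | C=CC[C@]1([C@H](C)[C@H](O)c2cc(OC)c(OC)c(OC)c2)C=C(OC)C(=O)CC1
F5 | step 9 | bis(trimethylsilyl) derivative of F4 (side-chain silyl ether and ring 1-silyloxy diene) | C=CC[C@]1([C@H](C)[C@H](O[Si](C)(C)C)c2cc(OC)c(OC)c(OC)c2)C=C(OC)C(O[Si](C)(C)C)=CC1
F6 | step 9 | (4S)-2-methoxy-4-(prop-2-en-1-yl)-4-[(1S,2S)-1-(3,4,5-trimethoxyphenyl)-1-(trimethylsilyloxy)propan-2-yl]cyclohexa-2,5-dien-1-one | C=CC[C@]1([C@H](C)[C@H](O[Si](C)(C)C)c2cc(OC)c(OC)c(OC)c2)C=C(OC)C(=O)C=C1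
F7 | step 9 | (4S)-4-[(1S,2S)-1-hydroxy-1-(3,4,5-trimethoxyphenyl)propan-2-yl]-2-methoxy-4-(prop-2-en-1-yl)cyclohexa-2,5-dien-1-one | C=CC[C@]1([C@H](C)[C@H](O)c2cc(OC)c(OC)c(OC)c2)C=C(OC)C(=O)C=C1
F8 | step 10 | 7-(phenylselanyl) derivative of 18 (C7 epimers) | C=CC[C@]12C=C(OC)C(=O)C([Se]c3ccccc3)[C@H]1O[C@H](c1cc(OC)c(OC)c(OC)c1)[C@H]2C
F9 | step 10 | 7-(phenylseleninyl) derivative of 18 (selenoxide of F8) | C=CC[C@]12C=C(OC)C(=O)C([Se](=O)c3ccccc3)[C@H]1O[C@H](c1cc(OC)c(OC)c(OC)c1)[C@H]2C
F10 | step 7 | methyl (2Z,4S,5S,6S)-6-(1-ethoxyethoxy)-2-methoxy-5-methyl-4-(prop-2-en-1-yl)-6-(3,4,5-trimethoxyphenyl)hex-2-enoate (acetal epimers) | CCOC(C)O[C@H](c1cc(OC)c(OC)c(OC)c1)[C@H]([C@H](CC=C)/C=C(\OC)C(=O)OC)C
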